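The data are simulated for an exercise, and the scatter is random.

I looked for slowness in the earlier runs and found none: the theta run read much the same at 15.0 min as at 120 min. So I dropped the clock and drew each flask against ξ, the equivalents of X charged per E.

common to all: E 0.050 M
- theta: X 0.029 M; G 1 mM; run made earlier
- zeta: X 0.23 M; G 1 mM; run made earlier
- Thursday's: X 0.150 M; G 1.00 mM; time 4.0 h
- Wednesday's: X 0.125 M; G 1.00 mM; time 4.0 h
- Sunday's: X 0.0250 M; G 1.00 mM; time 4.0 h

| run | time / min | Z / % | L / % | E / % |
|---|---|---|---|---|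
| theta | 15.0 | 43.1 | 0.2 | 48.8 |
| theta | 40.0 | 43.5 | 0.2 | 48.6 |
| theta | 80.0 | 43.6 | 0 | 48.6 |
| theta | 120 | 43.3 | 0.3 | 47.9 |
| zeta | 10.0 | 0.4 | 61.8 | 0.2 |
| zeta | 20.0 | 0.2 | 61.9 | 0.5 |
| zeta | 50.0 | 0.2 | 62.5 | 0 |
| zeta | 120 | 0 | 62.0 | 0 |

(scatter of a reading: 0.5 percentage points)

- which of these holds the largest part of the E at the end of Thursday's (Z / L / E / D)
- which of these holds the largest part of the E at the end of Wednesday's (Z / L / E / D)
- which of these holds the largest part of the E at the end of Sunday's (Z / L / E / D)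
- Z at the end of Sunday's, in percent of the E charged

- steps that have been proposed: E + X -> Z; X + Z -> D; X + D <-> L; Z + G -> J

At the start of the curve, E falls and Z rises one for one. D needs Z first, so it starts flat, and on log paper it climbs with slope 2. I therefore carried a, the D formed per ξ squared, and read it from the theta run, with E its mean over the readings. There L is negligible and each D costs one extra X.

ξ = 0.580, E = 48.5 %
D = ξ − (1 − E) = 6.47 %
a = D/(ξ·ξ) = 0.192

G can take at most g = 2.00 % of the E as J. Taking all of it, 1 − E − D − g gives Z = 43.0 % in theta, and the mean reading, which I had not used, is 43.4 %.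

Next came the crossing, where Z overtakes E:

ξ = 0.622

Sunday's curve stops at the ξ of its charge, short of that crossing:

ξ = 0.500
D = a·ξ·ξ = 4.81 %
E = 1 − ξ + D = 54.8 %
Z = 1 − E − D − g = 38.4 %

So I expected E to lead on Sunday's. Thursday's and Wednesday's, at ξ of 3.00 and 2.50, lie outside this rule.

The forecast gave D for Thursday's, D for Wednesday's, E for Sunday's and Z at 39.7 %, from the view that “The runs are finished by the first sample”.

The flasks gave D at 64.8 % on Thursday's, D at 79.6 % on Wednesday's, and E at 54.6 % on Sunday's, with Z at 38.8 %.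

    E + X → Z (k = 1.69 M⁻¹ s⁻¹)
    X + Z → D (k = 0.548 M⁻¹ s⁻¹)
    X + D ⇌ L (K = 16.5 M⁻¹, k = 2.80 M⁻¹ s⁻¹)
    Z + G → J (k = 0.0874 M⁻¹ s⁻¹)

On Sunday's, a·ξ·ξ stood for D, which came to 4.58 %. Sunday's Z stayed at 38.8 % because of the wearing away of X together with the falling level of G: without the first, Z came to 0 %, and without the second, to 11.6 %. My reckoning held no clock, and ten times the time left Z at 38.8 %. For the neighbour flask with 0.043 M of X, ξ is 0.860, so a gives D = 14.2 %, E = 28.2 % and Z = 55.6 %. That flask held D at 14.9 %, E at 28.9 % and Z at 54.2 %.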